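- Monday's charge holds 0.320 M partner against 0.400 M substrate, and one of each makes one product. Partner is therefore the limiting reagent, and the ceiling for Monday's flask is 80.0% of the substrate.

| flask | substrate | partner | free catalyst | time |
|---|---|---|---|---|
| Tuesday's | 0.100 M | 0.0800 M | 0.00800 M |  |
| Wednesday's | 0.200 M | 0.0800 M | 0.00800 M |  |
| Monday's | 0.400 M | 0.320 M | 0.00800 M | 43 h |

| run | time / h | [product] / M |
|---|---|---|
| Tuesday's run | 7.2 | 0.0329 |
| Tuesday's run | 14 | 0.0426 |
| Tuesday's run | 22 | 0.0489 |
| Tuesday's run | 29 | 0.0507 |
| Tuesday's run | 36 | 0.0520 |
| Tuesday's run | 43 | 0.0533 |
| Wednesday's run | 7.2 | 0.0537 |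
| Wednesday's run | 14 | 0.0631 |
| Wednesday's run | 22 | 0.0682 |
| Wednesday's run | 29 | 0.0688 |
| Wednesday's run | 36 | 0.0699 |
| Wednesday's run | 43 | 0.0700 |

(each reading ± 3 × 10⁻⁴ M)

1. reaction order in [substrate] at the outset, round the charge of the Tuesday's run, defined at two percent of the substrate turned into product (one fixed amount of product, the same in the runs compared)
2. product in the Monday's run at 43 h, as a share of the substrate charged

- Overall: substrate + partner -> product, with free catalyst as catalyst.
- Constant volume, constant temperature.
- An order is taken over about fifteen percent of the charge, up and down.

- Monday's flask could reach that ceiling only if every partner ended in product. Yet Wednesday's product levels off at 0.0700 M, below its partner charge of 0.0800 M.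
- A scale for this is the partner odds: product made, divided by partner charged that is not in product. The zero of the scale is an even split, odds of 1, which on Monday's flask gives 40.0%; the ceiling lies at endless odds.
- Wednesday's last reading gives odds of 7.00. Tuesday's gives 2.00, but Tuesday's product still rose 0.00130 M between its last two readings, while Wednesday's rose 1.00 × 10⁻⁴ M. So Wednesday's flask is the one to read.
- The reckoning here assumes that product formation is first order in partner and that the other path goes as partner squared, so the odds follow substrate per partner. Wednesday's flask gives 2.80 as the split number, the odds divided by substrate per partner at the charge.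
- Monday's substrate per partner gives odds of 3.50, and so 62.2% of the substrate, if Monday's product has levelled off by the time asked, as Wednesday's readings had.
- Wednesday's first reading stands 1.63 times Tuesday's, an order of 0.707. Wednesday's flask has by then used more partner, so the reckoning here takes the order as about one.
- The forecast gives 68% and an order of 0.97, from a reversible reaction, adding that “inhibition could leave a small shortfall”.
- Monday's flask gives 62.5%, and the order is 1.0, with Wednesday's rate 2.0 times Tuesday's at the same product made.

    2 free catalyst ⇌ catalyst dimer, settled at all times (164.0 /M)
    free catalyst + substrate + partner → product + free catalyst (319.3 /M²/h)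
    2 partner → lost reagent (0.3085 /M/h)
    free catalyst → spent catalyst (0.07956 /h)

- Monday's 62.5% means odds of 3.58, a split number of 2.86. Tuesday's flask has the same substrate per partner as Monday's, so the split number 2.80 gives 0.0622 M product for Tuesday's flask, while its last reading stands at 0.0533 M, half of its substrate having turned at 25.8 h.

The earlier runs and the new flask were computed with constants of no real substance; scatter was added.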